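A direct plan would complete the protected 4-aryl-2-naphthoic acid first and attach the chiral side chain last.
It would condense the γ-keto acid A1 Perkin-fashion to the arylidene butenolide A2 and open and cyclodehydrate A2 in hot methanolic HCl to the methyl naphthoate A3. It would then saponify A3 to the acid A4, couple A4 with tribenzyl (R)-danshensu A5 to the heptabenzyl compound A6, and hydrogenolyse.
The weakest step would be the acid cyclodehydration of A2. The ring (C4–C4a) could close only from the (E)-alkene, onto a ketone made poorly electrophilic by its own dialkoxyaryl group, in hot HCl that aryl benzyl ethers tolerate badly.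
Second, the same carboxyl group would be esterified (A3), freed (A4) and esterified again (A6), which is three operations with no gain in complexity.
Third, the carbodiimide/DMAP coupling of A4 with A5 would be the step least welcome on precious material. The α-hydroxy ester is a poor nucleophile, N-acylurea can form, and base can epimerise the only stereocentre once both fragments are complete.

**Plan of the new route**
Feature: in ring B (C1–C4, C4a, C8a), C2 carries the whole ester side chain and lies between two CH groups (C1–H, C3–H). C4 is bonded to two identical catechol rings, the fused ring A and the pendant ring C.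
Cut 1 (key step): both ring bonds of C2 (C1–C2 and C2–C3) are cut at once. A "C–CO2R*" unit is excised and ring B contracts to the five-membered ring of the 1-aryl-1H-indene 5. C2 and its carbonyl go with (R)-danshensu as the diazoacetate 10.
Cut 2: the indene C1–C7a bond is opened to a 1,3-diarylallyl cation with identical ends. This leads back to alcohol 4 and, by an aldol cut, to chalcone 3 from 1 and 2.
Ring order: the five-membered carbocycle on ring A comes first, then a transient cyclopropane, then ring B by one-carbon ring expansion. Ring B is never closed by a cyclisation.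
The weak steps vanish. There is no ketone cyclodehydration and no alkene geometry, because the inserted carbon can only end up between C1 and C3. There is no ester shuffle, because the carboxyl carbon arrives already esterified. The ester C–O bond is made first, on a cheap acyl bromide, not last.

Key step: step 6

Assumption: sodium (R)-danshensu, 1 and 2 are taken as commercial; the stereocentre of the target is (R), as in natural danshensu, and is never created or broken in the route.

## Route

Step 1
Reactants: 1 3,4-bis(benzyloxy)benzaldehyde; 2 1-[3,4-bis(benzyloxy)phenyl]ethan-1-one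
Product: 3 (E)-1,3-bis[3,4-bis(benzyloxy)phenyl]prop-2-en-1-one
Conditions: KOH, EtOH–THF, rt
Reagents that add atoms: none
Why: Claisen–Schmidt aldol condensation of a non-enolisable aldehyde with a methyl ketone should give the (E)-chalcone, and aryl benzyl ethers are inert to hydroxide.

Step 2
Reactants: 3 (E)-1,3-bis[3,4-bis(benzyloxy)phenyl]prop-2-en-1-one
Product: 4 (±)-(E)-1,3-bis[3,4-bis(benzyloxy)phenyl]prop-2-en-1-ol
Conditions: NaBH4, CeCl3·7H2O, MeOH–THF, 0 °C; aq. NaHCO3
Reagents that add atoms: none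
Why: Luche reduction should deliver 1,2-hydride addition to the enone, and the carbinol centre may be racemic because it is flattened to an allyl cation in the next step.

Step 3
Reactants: 4 (±)-(E)-1,3-bis[3,4-bis(benzyloxy)phenyl]prop-2-en-1-ol
Product: 5 (±)-5,6-bis(benzyloxy)-1-[3,4-bis(benzyloxy)phenyl]-1H-indene
Conditions: Bi(OTf)3 (5 mol %), CH2Cl2–MeNO2 (0.02 M), rt; neutral work-up, kept away from base
Reagents that add atoms: none
Why: Ionisation of the doubly activated alcohol should give a 1,3-diarylallyl cation with identical termini which, after E/Z equilibration, closes by intramolecular Friedel–Crafts allylic alkylation (the known cationic cyclisation of aryl allyl cations to indenes) at the ring carbon para to the 3-benzyloxy group, so only one constitution can arise from either end, and the new C1 centre is racemic and is erased in step 6.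

Step 4
Reactants: 6 sodium (2R)-3-(3,4-dihydroxyphenyl)-2-hydroxypropanoate (sodium danshensu)
Product: 8 diphenylmethyl (2R)-3-[3,4-bis(benzyloxy)phenyl]-2-hydroxypropanoate, via diphenylmethyl (2R)-3-(3,4-dihydroxyphenyl)-2-hydroxypropanoate 7 (not isolated)
Conditions: Ph2CHBr (1.0 equiv), DMF, rt, N2; then BnBr (2.2 equiv), K2CO3, rt
Reagents that add atoms: bromodiphenylmethane, BrC(c1ccccc1)c1ccccc1; benzyl bromide, BrCc1ccccc1
Why: The carboxylate, the only anion present, should be alkylated first to the bulky diphenylmethyl ester (chosen to shield the α-H in steps 5 and 6), K2CO3 then deprotonates only the two phenols for Williamson benzylation, the secondary alcohol stays free, and no bond at the (R) centre is touched.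

Step 5
Reactants: 8 diphenylmethyl (2R)-3-[3,4-bis(benzyloxy)phenyl]-2-hydroxypropanoate
Product: 10 diphenylmethyl (2R)-3-[3,4-bis(benzyloxy)phenyl]-2-[(diazoacetyl)oxy]propanoate, via diphenylmethyl (2R)-3-[3,4-bis(benzyloxy)phenyl]-2-[(bromoacetyl)oxy]propanoate 9 (not isolated)
Conditions: BrCH2COBr, NaHCO3, MeCN, 0 °C; aqueous work-up; then TsNHNHTs, DBU, THF, 0 °C, 10 min
Reagents that add atoms: bromoacetyl bromide, O=C(Br)CBr; N,N'-ditosylhydrazine, Cc1ccc(cc1)S(=O)(=O)NNS(=O)(=O)c1ccc(C)cc1
Why: The acyl bromide acylates the alcohol oxygen with only hydrogencarbonate present (C–O bond at the stereocentre retained), and N-alkylation of ditosylhydrazine by 9 followed by twofold sulfinate elimination (ditosylhydrazine diazoacetate synthesis, Bamford–Stevens type) should give 10 within minutes at 0 °C, an exposure to DBU that lactate-type α-acyloxy esters are known to tolerate.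

Step 6
Reactants: 5 (±)-5,6-bis(benzyloxy)-1-[3,4-bis(benzyloxy)phenyl]-1H-indene; 10 diphenylmethyl (2R)-3-[3,4-bis(benzyloxy)phenyl]-2-[(diazoacetyl)oxy]propanoate
Product: 13 diphenylmethyl (2R)-3-[3,4-bis(benzyloxy)phenyl]-2-({6,7-bis(benzyloxy)-4-[3,4-bis(benzyloxy)phenyl]naphthalene-2-carbonyl}oxy)propanoate, via diphenylmethyl (2R)-3-[3,4-bis(benzyloxy)phenyl]-2-{[bromo(diazo)acetyl]oxy}propanoate 11 (not isolated), via diphenylmethyl (2R)-3-[3,4-bis(benzyloxy)phenyl]-2-({3,4-bis(benzyloxy)-6-[3,4-bis(benzyloxy)phenyl]-1-bromo-1,1a,6,6a-tetrahydrocyclopropa[a]indene-1-carbonyl}oxy)propanoate 12 (not isolated)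
Conditions: 10 (1.5 equiv), DBU, NBS, CH2Cl2, 0 °C, 5 min; cold SiO2 plug; filtrate added slowly to 5, Rh2(esp)2 (1 mol %), 2,6-di-tert-butylpyridine, CH2Cl2, 0 °C → rt
Reagents that add atoms: N-bromosuccinimide, O=C1CCC(=O)N1Br (its Br stands only in 11 and 12 and leaves again as bromide; 13 holds atoms of 5 and 10 only)
Why: NBS/DBU brominates the diazo carbon of 10 to 11, whose Rh(II) carbenoid [Br–C–CO2R*] should cyclopropanate the only alkene present, the electron-rich styrene-type C2=C3 bond of 5, anti to the C1 aryl group, so that both new C–C bonds (naphthalene C1–C2 and C2–C3) are made at one carbon. Bromocyclopropane 12 should then ionise with disrotatory 2π-electrocyclic opening of the internal C1a–C6a bond (Woodward–Hoffmann–DePuy rule), pushed by the para-benzyloxy group of the fused ring, and the six-membered benzylic allyl cation loses the doubly benzylic H of the aryl-bearing carbon to the hindered pyridine, which turns the five-membered ring into the second benzenoid ring. The closest known reaction type is the halocarbene cyclopropanation–ring expansion of indenes to 2-substituted naphthalenes (Parham/Ciamician–Dennstedt-type carbon-atom insertion), which is also run with halodiazoacetates and Rh2(esp)2 on indoles. The three-membered ring closes by [2+1] cycloaddition and ring B arises by ring expansion rather than cyclisation, so no position on an arene and no alkene geometry has to be chosen, because the carbene carbon can only end up between indene C2 and C3, meta to the aryl-bearing carbon. The three ring stereocentres of 12 and the racemic C1 of 5 are transient and are all erased on aromatisation, so every diastereomer should converge on 13 (an exo-bromide that cannot open directly can epimerise by reversible donor–acceptor ring opening), while the (R) centre lies three bonds from the reacting carbon and is not touched. The step needs the alkene to win over the arenes and benzylic C–H bonds, which the nucleophilicity of the p-alkoxystyrene bond secures, and it needs 5 not to shift to the conjugated 3-aryl-1H-indene (which would give the 1-aryl-2-naphthoate), which removal of DBU on the plug and a base far too weak to deprotonate an indene secure.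

Step 7
Reactants: 13 diphenylmethyl (2R)-3-[3,4-bis(benzyloxy)phenyl]-2-({6,7-bis(benzyloxy)-4-[3,4-bis(benzyloxy)phenyl]naphthalene-2-carbonyl}oxy)propanoate
Product: 14 eritrichin, (2R)-3-(3,4-dihydroxyphenyl)-2-{[4-(3,4-dihydroxyphenyl)-6,7-dihydroxynaphthalene-2-carbonyl]oxy}propanoic acid
Conditions: H2 (1 atm), 10 % Pd/C, THF–MeOH, trace AcOH, rt; filtration under Ar
Reagents that add atoms: none
Why: Catalytic hydrogenolysis should cleave the six aryl benzyl ethers and the diphenylmethyl ester, whereas the naphthalene and the non-benzylic secondary naphthoate C–O bond, and with it the (R) centre, are inert, and the slightly acidic, air-free medium protects the three catechols.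

## Compound list

1 | 3,4-bis(benzyloxy)benzaldehyde | O=Cc1ccc(OCc2ccccc2)c(OCc2ccccc2)c1 | starting material
2 | 1-[3,4-bis(benzyloxy)phenyl]ethan-1-one | CC(=O)c1ccc(OCc2ccccc2)c(OCc2ccccc2)c1 | starting material
3 | (E)-1,3-bis[3,4-bis(benzyloxy)phenyl]prop-2-en-1-one | O=C(/C=C/c1ccc(OCc2ccccc2)c(OCc2ccccc2)c1)c1ccc(OCc2ccccc2)c(OCc2ccccc2)c1 | intermediate
4 | (±)-(E)-1,3-bis[3,4-bis(benzyloxy)phenyl]prop-2-en-1-ol | OC(/C=C/c1ccc(OCc2ccccc2)c(OCc2ccccc2)c1)c1ccc(OCc2ccccc2)c(OCc2ccccc2)c1 | intermediate
5 | (±)-5,6-bis(benzyloxy)-1-[3,4-bis(benzyloxy)phenyl]-1H-indene | C1(c2ccc(OCc3ccccc3)c(OCc3ccccc3)c2)C=Cc2cc(OCc3ccccc3)c(OCc3ccccc3)cc21 | intermediate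
6 | sodium (2R)-3-(3,4-dihydroxyphenyl)-2-hydroxypropanoate | [Na+].[O-]C(=O)[C@H](O)Cc1ccc(O)c(O)c1 | starting material
7 | diphenylmethyl (2R)-3-(3,4-dihydroxyphenyl)-2-hydroxypropanoate | O[C@H](Cc1ccc(O)c(O)c1)C(=O)OC(c1ccccc1)c1ccccc1 | intermediate
8 | diphenylmethyl (2R)-3-[3,4-bis(benzyloxy)phenyl]-2-hydroxypropanoate | O[C@H](Cc1ccc(OCc2ccccc2)c(OCc2ccccc2)c1)C(=O)OC(c1ccccc1)c1ccccc1 | intermediate
9 | diphenylmethyl (2R)-3-[3,4-bis(benzyloxy)phenyl]-2-[(bromoacetyl)oxy]propanoate | BrCC(=O)O[C@H](Cc1ccc(OCc2ccccc2)c(OCc2ccccc2)c1)C(=O)OC(c1ccccc1)c1ccccc1 | intermediate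
10 | diphenylmethyl (2R)-3-[3,4-bis(benzyloxy)phenyl]-2-[(diazoacetyl)oxy]propanoate | [N-]=[N+]=CC(=O)O[C@H](Cc1ccc(OCc2ccccc2)c(OCc2ccccc2)c1)C(=O)OC(c1ccccc1)c1ccccc1 | intermediate
11 | diphenylmethyl (2R)-3-[3,4-bis(benzyloxy)phenyl]-2-{[bromo(diazo)acetyl]oxy}propanoate | [N-]=[N+]=C(Br)C(=O)O[C@H](Cc1ccc(OCc2ccccc2)c(OCc2ccccc2)c1)C(=O)OC(c1ccccc1)c1ccccc1 | intermediate
12 | diphenylmethyl (2R)-3-[3,4-bis(benzyloxy)phenyl]-2-({3,4-bis(benzyloxy)-6-[3,4-bis(benzyloxy)phenyl]-1-bromo-1,1a,6,6a-tetrahydrocyclopropa[a]indene-1-carbonyl}oxy)propanoate (mixture of ring diastereomers) | O=C(O[C@H](Cc1ccc(OCc2ccccc2)c(OCc2ccccc2)c1)C(=O)OC(c1ccccc1)c1ccccc1)C1(Br)C2C1c1cc(OCc3ccccc3)c(OCc3ccccc3)cc1C2c1ccc(OCc2ccccc2)c(OCc2ccccc2)c1 | intermediate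
13 | diphenylmethyl (2R)-3-[3,4-bis(benzyloxy)phenyl]-2-({6,7-bis(benzyloxy)-4-[3,4-bis(benzyloxy)phenyl]naphthalene-2-carbonyl}oxy)propanoate | O=C(O[C@H](Cc1ccc(OCc2ccccc2)c(OCc2ccccc2)c1)C(=O)OC(c1ccccc1)c1ccccc1)c1cc(-c2ccc(OCc3ccccc3)c(OCc3ccccc3)c2)c2cc(OCc3ccccc3)c(OCc3ccccc3)cc2c1 | intermediate
14 | eritrichin | O=C(O[C@H](Cc1ccc(O)c(O)c1)C(=O)O)c1cc(-c2ccc(O)c(O)c2)c2cc(O)c(O)cc2c1 | target

## Summary

Total steps: 7. Longest linear sequence: 5 (steps 1, 2, 3, 6, 7).

**Steps most likely to fail**

**Step 6.** The bromocarbenoid may be lost before it reaches the alkene, by dimerisation, by C–H insertion or ylide formation at benzylic ether sites, or by attack on its own side chain. Traces of base may also shift the double bond of the indene.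
- The fallback sets out from 5 and 10 and returns at 13. The oxidation level is supplied by an external oxidant instead of a leaving group on the carbene carbon.
- Slow addition of the unhalogenated diazoacetate 10 to 5 with Rh2(OAc)4 (classical indene cyclopropanation) should give diphenylmethyl (2R)-3-[3,4-bis(benzyloxy)phenyl]-2-({3,4-bis(benzyloxy)-6-[3,4-bis(benzyloxy)phenyl]-1,1a,6,6a-tetrahydrocyclopropa[a]indene-1-carbonyl}oxy)propanoate F1 as a mixture of diastereomers.
- DDQ in CH2Cl2 should then abstract hydride from the doubly benzylic C6–H. The cyclopropylcarbinyl cation should open its internal C1a–C6a bond to the p-benzyloxybenzyl cation, and loss of the α-ester proton should give 13.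

**Step 3.** The strongly stabilised allyl cation may be too unreactive for ring closure, so that intermolecular arylation or acid-induced oligomerisation of the electron-rich indene takes over.
- The fallback sets out from 1 and returns at 5. The five-membered ring is closed by acylation at its other end (indene C3–C3a).
- Knoevenagel condensation of 1 with Meldrum's acid would give 5-[3,4-bis(benzyloxy)benzylidene]-2,2-dimethyl-1,3-dioxane-4,6-dione F2.
- Conjugate addition of [3,4-bis(benzyloxy)phenyl]magnesium bromide F3 (from commercial 4-bromo-1,2-bis(benzyloxy)benzene and Mg) would give the symmetric 5-{bis[3,4-bis(benzyloxy)phenyl]methyl}-2,2-dimethyl-1,3-dioxane-4,6-dione F4.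
- Sc(OTf)3-catalysed intramolecular Friedel–Crafts acylation in hot MeNO2, in which either of the two identical rings may react, would give (±)-5,6-bis(benzyloxy)-3-[3,4-bis(benzyloxy)phenyl]-2,3-dihydro-1H-inden-1-one F5.
- NaBH4 would give (±)-5,6-bis(benzyloxy)-3-[3,4-bis(benzyloxy)phenyl]-2,3-dihydro-1H-inden-1-ol F6, and catalytic TsOH in warm toluene would dehydrate it to 5.

**Step 5.** The amidine base may partly epimerise the α-acyloxy ester centre or attack the bromoacetate.
- The fallback sets out from 8 and returns at 10. The whole C2N2 unit is delivered in one acylation, without DBU.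
- Commercial glyoxylic acid chloride p-toluenesulfonylhydrazone and N,N-dimethylaniline in CH2Cl2 at 0 °C would give diphenylmethyl (2R)-3-[3,4-bis(benzyloxy)phenyl]-2-({[2-(4-methylbenzenesulfonyl)hydrazinylidene]acetyl}oxy)propanoate F7.
- Et3N would then eliminate sulfinate from F7 to give 10.

## Further compounds

F1 | step 6 | diphenylmethyl (2R)-3-[3,4-bis(benzyloxy)phenyl]-2-({3,4-bis(benzyloxy)-6-[3,4-bis(benzyloxy)phenyl]-1,1a,6,6a-tetrahydrocyclopropa[a]indene-1-carbonyl}oxy)propanoate | O=C(O[C@H](Cc1ccc(OCc2ccccc2)c(OCc2ccccc2)c1)C(=O)OC(c1ccccc1)c1ccccc1)C1C2C1c1cc(OCc3ccccc3)c(OCc3ccccc3)cc1C2c1ccc(OCc2ccccc2)c(OCc2ccccc2)c1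
F2 | step 3 | 5-[3,4-bis(benzyloxy)benzylidene]-2,2-dimethyl-1,3-dioxane-4,6-dione | CC1(C)OC(=O)C(=Cc2ccc(OCc3ccccc3)c(OCc3ccccc3)c2)C(=O)O1
F3 | step 3 | [3,4-bis(benzyloxy)phenyl]magnesium bromide | Br[Mg]c1ccc(OCc2ccccc2)c(OCc2ccccc2)c1
F4 | step 3 | 5-{bis[3,4-bis(benzyloxy)phenyl]methyl}-2,2-dimethyl-1,3-dioxane-4,6-dione | CC1(C)OC(=O)C(C(c2ccc(OCc3ccccc3)c(OCc3ccccc3)c2)c2ccc(OCc3ccccc3)c(OCc3ccccc3)c2)C(=O)O1
F5 | step 3 | (±)-5,6-bis(benzyloxy)-3-[3,4-bis(benzyloxy)phenyl]-2,3-dihydro-1H-inden-1-one | O=C1CC(c2ccc(OCc3ccccc3)c(OCc3ccccc3)c2)c2cc(OCc3ccccc3)c(OCc3ccccc3)cc21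
F6 | step 3 | (±)-5,6-bis(benzyloxy)-3-[3,4-bis(benzyloxy)phenyl]-2,3-dihydro-1H-inden-1-ol | OC1CC(c2ccc(OCc3ccccc3)c(OCc3ccccc3)c2)c2cc(OCc3ccccc3)c(OCc3ccccc3)cc21
F7 | step 5 | diphenylmethyl (2R)-3-[3,4-bis(benzyloxy)phenyl]-2-({[2-(4-methylbenzenesulfonyl)hydrazinylidene]acetyl}oxy)propanoate | Cc1ccc(cc1)S(=O)(=O)NN=CC(=O)O[C@H](Cc1ccc(OCc2ccccc2)c(OCc2ccccc2)c1)C(=O)OC(c1ccccc1)c1ccccc1
A1 | direct plan | 4-[3,4-bis(benzyloxy)phenyl]-4-oxobutanoic acid | OC(=O)CCC(=O)c1ccc(OCc2ccccc2)c(OCc2ccccc2)c1
A2 | direct plan | (3E)-3-[3,4-bis(benzyloxy)benzylidene]-5-[3,4-bis(benzyloxy)phenyl]furan-2(3H)-one | O=C1OC(c2ccc(OCc3ccccc3)c(OCc3ccccc3)c2)=C/C1=C\c1ccc(OCc2ccccc2)c(OCc2ccccc2)c1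
A3 | direct plan | methyl 6,7-bis(benzyloxy)-4-[3,4-bis(benzyloxy)phenyl]naphthalene-2-carboxylate | COC(=O)c1cc(-c2ccc(OCc3ccccc3)c(OCc3ccccc3)c2)c2cc(OCc3ccccc3)c(OCc3ccccc3)cc2c1
A4 | direct plan | 6,7-bis(benzyloxy)-4-[3,4-bis(benzyloxy)phenyl]naphthalene-2-carboxylic acid | OC(=O)c1cc(-c2ccc(OCc3ccccc3)c(OCc3ccccc3)c2)c2cc(OCc3ccccc3)c(OCc3ccccc3)cc2c1
A5 | direct plan | benzyl (2R)-3-[3,4-bis(benzyloxy)phenyl]-2-hydroxypropanoate | O[C@H](Cc1ccc(OCc2ccccc2)c(OCc2ccccc2)c1)C(=O)OCc1ccccc1
A6 | direct plan | benzyl (2R)-3-[3,4-bis(benzyloxy)phenyl]-2-({6,7-bis(benzyloxy)-4-[3,4-bis(benzyloxy)phenyl]naphthalene-2-carbonyl}oxy)propanoate | O=C(O[C@H](Cc1ccc(OCc2ccccc2)c(OCc2ccccc2)c1)C(=O)OCc1ccccc1)c1cc(-c2ccc(OCc3ccccc3)c(OCc3ccccc3)c2)c2cc(OCc3ccccc3)c(OCc3ccccc3)cc2c1
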